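The data are simulated on assumed constants.

The left-handed product of the south-west run stood at 11.6% after 90.0 min and at 11.9% after 120 min, so we first ask whether that is a stop or a slow climb seen too briefly.

common to all: gas 170 mM (held)
- south-west: left-handed substrate 1.2 M; right-handed substrate 1.2 M; temperature −5 °C; run made earlier
- elm: left-handed substrate 0.80 M; right-handed substrate 0.80 M; temperature −5 °C; time 20 h
- ash: left-handed substrate 0.80 M; right-handed substrate 0.80 M; temperature 25 °C; time 20 h
- cedar: left-handed substrate 0.80 M; right-handed substrate 0.80 M; temperature −35 °C; time 20 h
- maple: left-handed substrate 0.80 M; right-handed substrate 0.80 M; temperature 55 °C; time 20 h

- south-west (time / min: left-handed product / %): 15.0: 1.9; 30.0: 2.9; 50.0: 6.4; 60.0: 4.6; 80.0: 10.9; 90.0: 11.6; 120: 11.9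

(standard deviation of a reading: 1 percentage point)

- which flask leads in amount of left-handed product, in percent of the left-handed substrate and right-handed substrate together charged ("all alike" within 1.5 percentage points) (elm / ash / cedar / maple / all alike)
- how much left-handed product is there at the end, in percent of the left-handed substrate and right-handed substrate together charged: elm
- how much left-handed product is there at the end, in percent of the left-handed substrate and right-handed substrate together charged: ash
- how much left-handed product is there at the end, in percent of the left-handed substrate and right-handed substrate together charged: cedar
- how much left-handed product is there at the end, in percent of the left-handed substrate and right-handed substrate together charged: maple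

- coupling partner is single-handed; left-handed substrate and right-handed substrate are mirror images of each other, charged as a racemate, each of them at the stated concentration
- at the start none of the gas is in solution
- the earlier runs do not show what temperature does; that part of a forecast is a guess
- the handed part of coupling partner does not stay in what it makes, so the products of the two hands are mirror images too

Those two readings differ by 0.3 percentage points, and one reading is good to 1 point, so we do not read a stop from them. We assume that the held gas keeps c(coupling partner) steady. The left-handed substrate then has one steady chance of reacting per hour, whatever its concentration (a pseudo-first-order step). It is half of the charge, so the climb of the south-west run to 90.0 min gives, as a reading, a lifetime of 6.47 h.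

Our one number is the count of lifetimes, the flask's time divided by that lifetime: for elm, 3.09. The share of left-handed substrate left is exp(−count), for elm 4.54%, which makes 47.7% left-handed product in elm.

Is one number enough? Temperature is a guess: with a doubling per 10 degrees, the count is 24.7 in ash, 198 in maple and 0.387 in cedar. On that guess cedar gives 16.0% left-handed product. Ash and maple then both come to our ceiling, half of the charge, so this count does not separate them. That ceiling also assumes that right-handed substrate does not become left-handed, which the south-west run does not show.

The forecast gave elm 12%, ash 6%, cedar 6% and maple 3%, with elm leading: “I read the plateau as an equilibrium.” Our reckoning differs, since it reads no stop.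

The simulation gives elm 48.5%, ash 54.5%, cedar 9.65% and maple 44.9%, so ash leads, above our ceiling.

    coupling partner + right-handed substrate → right-handed product (k = 3.70 /M/h, Ea = 79.0 kJ/mol)
    gas ⇌ coupling partner, rate k2*(csat - [coupling partner]) (kL = 81.0 /h)
    coupling partner → decomposition product (k = 2.80 × 10⁻⁴ /h, Ea = 107 kJ/mol)
    coupling partner + left-handed substrate → left-handed product (k = 8.30 /M/h, Ea = 48.0 kJ/mol)
    left-handed substrate ⇌ right-handed substrate (k = 0.130 /h, Ea = 101 kJ/mol)
    (constants at 25 °C)

Our count for elm left 4.54% of its left-handed substrate, and elm holds 4.5% of the left-handed substrate charged. Cedar keeps 81% of its charged left-handed substrate after 20.0 h, a count of 0.214. Ten times the time makes that 2.14, which gives 44.1% left-handed product, and cedar holds 44.2% after 200 h.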